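Ring locants used below: O1, O2, C3 (bears CH2CO2H), C4 (ethyl), C5 (CH2), C6 (quaternary); side chain C1'–C8' with stereocentres C2' (methyl) and C4' (ethyl).

**Plan**
- Retrosynthesis: the exocyclic C3–CH2CO2H bond is cut first (peroxyacetal plus ketene acetal). Then the ring bonds C5–C6 and O2–C3 are cut together, giving the silylperoxy ketal of an ethyl ketone (C6, O1, O2, ethyl, side chain) and a trans-2-ethylcyclopropyl silyl ether (C3, C4, C5).
- Enabling feature: C6 is a ketone-level carbon carrying the O1–O2 unit, so it becomes a peroxycarbenium ion on ionisation. C3(O)–C4–C5 is a homoenolate pattern, i.e. a ring-opened cyclopropanol. The ring O1–O2–C3–C4–C5–C6 is therefore a formal [3+3] union.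
- Forward: the side-chain ketone is made by two copper-catalysed conjugate additions and turned into the peroxy ketal (steps 1–6). The cyclopropyl silyl ether comes from an asymmetric cyclopropanation and a Baeyer–Villiger degradation (steps 7–11). The annulation closes the only ring (step 12), the acetate arm is added at C3 (step 13), and the ester is saponified (step 14).
- Stereochemistry: C2' and C4' come from ligand-controlled conjugate additions. C4 comes from the dioxaborolane-controlled cyclopropanation and is carried through untouched. C3 comes from axial attack on the cyclic peroxycarbenium ion, cis to the C4 ethyl group. C6 arises in step 12 with at best weak 1,3-induction; the 6R epimer is secured by separating the diastereomeric peroxyacetals.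

Key step: step 12

Assumption: in steps 1 and 4 the configuration is taken to be set by the ligand alone. Which ligand antipode gives which face is assumed, not known here. If ester and enone follow the same model, the two steps need opposite antipodes; the mirror-image ligand would be used wherever the opposite sense is found.

**Step 1**
Reactants: 1 methyl (E)-pent-2-enoate
Product: 2 methyl (S)-3-ethylheptanoate
Conditions: n-BuMgBr, CuBr·SMe2 (cat.), (R)-1-[(S)-2-(diphenylphosphino)ferrocenyl]ethyldicyclohexylphosphine (cat.), t-BuOMe, −75 °C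
Reagents that add atoms: n-butylmagnesium bromide CCCC[Mg]Br
Why: Copper-catalysed asymmetric conjugate addition of a Grignard reagent to an acyclic enoate; the copper–diphosphine complex delivers the butyl group to one face of the β-carbon and so sets the ethyl/butyl centre (C4' of the side chain) as S under ligand control.

**Step 2**
Reactants: 2 methyl (S)-3-ethylheptanoate
Product: 3 (S)-3-ethylheptanal
Conditions: i-Bu2AlH (1.05 equiv), CH2Cl2, −78 °C; then MeOH, aqueous potassium sodium tartrate
Reagents that add atoms: none
Why: Partial reduction of a methyl ester with i-Bu2AlH at low temperature stops at the aluminium hemiacetal, which gives the aldehyde on work-up; the β-stereocentre cannot epimerise.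

**Step 3**
Reactants: 3 (S)-3-ethylheptanal
Product: 4 (S,E)-7-ethylundec-4-en-3-one
Conditions: Ph3P=CHC(O)Et, toluene, 80 °C
Reagents that add atoms: 1-(triphenylphosphoranylidene)butan-2-one CCC(=O)C=P(c1ccccc1)(c1ccccc1)c1ccccc1
Why: Wittig olefination with a stabilised acyl ylide should give the (E)-enone selectively.

**Step 4**
Reactants: 4 (S,E)-7-ethylundec-4-en-3-one
Product: 5 (5S,7S)-7-ethyl-5-methylundecan-3-one
Conditions: MeMgBr, CuBr·SMe2 (cat.), (S)-1-[(R)-2-(diphenylphosphino)ferrocenyl]ethyldicyclohexylphosphine (cat.), t-BuOMe, −75 °C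
Reagents that add atoms: methylmagnesium bromide C[Mg]Br
Why: Copper-catalysed asymmetric conjugate addition of MeMgBr to an acyclic enone; the catalyst overrides the remote C7 centre and sets C5 as S (C2' of the side chain, 1,3-syn to the ethyl-bearing centre).

**Step 5**
Reactants: 5 (5S,7S)-7-ethyl-5-methylundecan-3-one
Product: 7 (5S,7S)-7-ethyl-3-hydroperoxy-3-methoxy-5-methylundecane, via dimethyl ketal 6 (not isolated)
Conditions: HC(OMe)3, MeOH, p-TsOH (cat.), rt; concentrate; then anhydrous H2O2 in Et2O, p-TsOH (cat.), 0 °C
Reagents that add atoms: trimethyl orthoformate COC(OC)OC; hydrogen peroxide OO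
Why: Acid-catalysed ketalisation followed by perhydrolysis of the ketal (exchange of one methoxy group for OOH through the oxocarbenium ion) gives the monoperoxy ketal; the ketal carbon forms as both epimers, which is immaterial because it is ionised in step 12.

**Step 6**
Reactants: 7 (5S,7S)-7-ethyl-3-hydroperoxy-3-methoxy-5-methylundecane
Product: 8 triethyl{[(5S,7S)-7-ethyl-3-methoxy-5-methylundecan-3-yl]peroxy}silane
Conditions: Et3SiCl, imidazole, CH2Cl2, 0 °C
Reagents that add atoms: chlorotriethylsilane CC[Si](Cl)(CC)CC
Why: O-silylation of the hydroperoxide under mild base caps the OOH as the triethylsilyl peroxide, the form used for Lewis-acid ionisation of peroxy ketals.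

**Step 7**
Reactants: 9 (E)-pent-2-en-1-ol
Product: 10 [(1S,2S)-2-ethylcyclopropyl]methanol
Conditions: Zn(CH2I)2·DME (from Et2Zn, CH2I2, DME), (4R,5R)-2-butyl-N,N,N',N'-tetramethyl-1,3,2-dioxaborolane-4,5-dicarboxamide (1.2 equiv), CH2Cl2, −10 °C to rt
Reagents that add atoms: diiodomethane ICI
Why: Dioxaborolane-controlled asymmetric Simmons–Smith cyclopropanation of an (E)-allylic alcohol; the zinc alkoxide–boronate complex delivers CH2 to one alkene face, stereospecifically giving the trans-cyclopropane with both ring centres S (the ethyl-bearing carbon becomes C4 of the target).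

**Step 8**
Reactants: 10 [(1S,2S)-2-ethylcyclopropyl]methanol
Product: 11 (1S,2S)-2-ethylcyclopropane-1-carboxylic acid
Conditions: TEMPO (cat.), NaOCl (cat.), NaClO2, MeCN/phosphate buffer pH 6.7, 35 °C
Reagents that add atoms: sodium chlorite [Na+].[O-]Cl=O
Why: Nitroxyl-catalysed oxidation with NaClO2 as terminal oxidant takes the primary alcohol through the aldehyde to the acid without touching the cyclopropane; the trans arrangement is the stable one, so α-epimerisation is not a concern.

**Step 9**
Reactants: 11 (1S,2S)-2-ethylcyclopropane-1-carboxylic acid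
Product: 12 1-[(1S,2S)-2-ethylcyclopropyl]ethan-1-one
Conditions: MeLi (2.2 equiv), Et2O, 0 °C to rt; inverse quench into aqueous NH4Cl
Reagents that add atoms: methyllithium [Li]C
Why: Addition of MeLi to the lithium carboxylate gives a stable dilithium gem-diolate that collapses to the methyl ketone only on work-up.

**Step 10**
Reactants: 12 1-[(1S,2S)-2-ethylcyclopropyl]ethan-1-one
Product: 13 (1S,2S)-2-ethylcyclopropyl acetate
Conditions: CF3CO3H (from (CF3CO)2O and urea–H2O2), Na2HPO4, CH2Cl2, 0 °C to rt
Reagents that add atoms: trifluoroperacetic acid OOC(=O)C(F)(F)F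
Why: Baeyer–Villiger oxidation; the cyclopropyl group migrates in preference to methyl with retention of configuration at the migrating carbon, giving the cyclopropyl acetate.

**Step 11**
Reactants: 13 (1S,2S)-2-ethylcyclopropyl acetate
Product: 15 triethyl{[(1S,2S)-2-ethylcyclopropyl]oxy}silane, via lithium cyclopropanolate 14 (not isolated)
Conditions: MeLi (2.0 equiv), Et2O, −78 to 0 °C; then Et3SiCl (1.05 equiv), −78 °C to rt
Reagents that add atoms: chlorotriethylsilane CC[Si](Cl)(CC)CC
Why: Double addition of MeLi cleaves the acetate to the lithium cyclopropanolate without the protic base that would open the ring to the aldehyde, and silylation in the same flask traps it as the silyl ether with retention.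

**Step 12**
Reactants: 8 triethyl{[(5S,7S)-7-ethyl-3-methoxy-5-methylundecan-3-yl]peroxy}silane; 15 triethyl{[(1S,2S)-2-ethylcyclopropyl]oxy}silane
Product: 17 (4S,6R)-4,6-diethyl-6-[(2S,4S)-4-ethyl-2-methyloctyl]-3-methoxy-1,2-dioxane, via 3-siloxy-1,2-dioxane 16 (not isolated)
Conditions: Me3SiOSO2CF3 (0.2 equiv), CH2Cl2, −78 to −40 °C; then MeOH, pyridinium p-toluenesulfonate, −40 to 0 °C; chromatographic separation of the C6 epimers
Reagents that add atoms: methanol CO
Why: Proposed new method: Me3SiOSO2CF3 ionises the methoxy group of 8 to the peroxycarbenium ion (C6=O1+–O2SiEt3), which is attacked by the electron-rich C5–C3 σ-bond of the siloxycyclopropane at its CH2 corner (homoenolate reactivity); the resulting γ-silylperoxy silyloxocarbenium ion is closed by O2 in a 6-exo-trig manner with loss of a silyl cation that turns the catalyst over, and methanolysis then exchanges the labile siloxy group at C3 for methoxy. The closest known reaction types are the Lewis-acid [3+2] annulation of peroxycarbenium ions from silylperoxy ketals with alkenes to 1,2-dioxolanes, Mukaiyama-type additions of silyl enol ethers to the same cations, and the addition of cyclopropyl silyl ethers to oxocarbenium ions as homoenolate equivalents; the step is their one-carbon homologue, a formal [3+3] annulation. The selectivity needed is cleavage of the C3–C5 bond and not of C3–C4, which is secured by attack at the unsubstituted CH2 carbon and by the siloxy group that stabilises positive charge at C3. C4 is carried over unchanged from 15 because no bond to it is made or broken. C6 is created in the C–C bond formation on a cation whose ethyl and β-branched alkyl arms are of similar size, so only weak 1,3-induction from the C2' methyl centre can bias the face; both C6 epimers should form, and the 6R epimer is isolated by chromatography of the diastereomeric peroxyacetals. C3 is left as an anomeric mixture on purpose, since it is ionised again in step 13.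

**Step 13**
Reactants: 17 (4S,6R)-4,6-diethyl-6-[(2S,4S)-4-ethyl-2-methyloctyl]-3-methoxy-1,2-dioxane
Product: 18 methyl 2-[(3S,4S,6R)-4,6-diethyl-6-[(2S,4S)-4-ethyl-2-methyloctyl]-1,2-dioxan-3-yl]acetate
Conditions: CH2=C(OMe)OSiMe2t-Bu (2 equiv), Me3SiOSO2CF3 (0.3 equiv), CH2Cl2, −78 °C
Reagents that add atoms: tert-butyl[(1-methoxyethenyl)oxy]dimethylsilane COC(=C)O[Si](C)(C)C(C)(C)C
Why: Lewis-acid substitution of a cyclic peroxyacetal by a silyl ketene acetal (Mukaiyama-type addition to the cyclic peroxycarbenium ion); the quaternary C6 forces the C4 ethyl group pseudoequatorial (a pseudoaxial ethyl would be syn-diaxial to a C6 alkyl group), and stereoelectronically preferred axial attack on this half-chair places the new C3 substituent cis to the C4 ethyl group, i.e. 3S.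

**Step 14**
Reactants: 18 methyl 2-[(3S,4S,6R)-4,6-diethyl-6-[(2S,4S)-4-ethyl-2-methyloctyl]-1,2-dioxan-3-yl]acetate
Product: 19 2-[(3S,4S,6R)-4,6-diethyl-6-[(2S,4S)-4-ethyl-2-methyloctyl]-1,2-dioxan-3-yl]acetic acid
Conditions: LiOH, THF/H2O, 0 °C; then cold dilute HCl to pH 3–4
Reagents that add atoms: lithium hydroxide [Li+].[OH-]
Why: Saponification of a methyl ester with LiOH followed by mild acidification; the dialkyl peroxide is stable to cold hydroxide and no stereocentre is touched as long as the reaction is kept cold and short.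

**Compound list**
1 | methyl (E)-pent-2-enoate | CC/C=C/C(=O)OC | starting material
2 | methyl (S)-3-ethylheptanoate | CCCC[C@H](CC)CC(=O)OC | intermediate
3 | (S)-3-ethylheptanal | CCCC[C@H](CC)CC=O | intermediate
4 | (S,E)-7-ethylundec-4-en-3-one | CCCC[C@H](CC)C/C=C/C(=O)CC | intermediate
5 | (5S,7S)-7-ethyl-5-methylundecan-3-one | CCCC[C@H](CC)C[C@H](C)CC(=O)CC | intermediate
6 | (5S,7S)-7-ethyl-3,3-dimethoxy-5-methylundecane (not isolated) | CCCC[C@H](CC)C[C@H](C)CC(OC)(OC)CC | intermediate
7 | (5S,7S)-7-ethyl-3-hydroperoxy-3-methoxy-5-methylundecane (both C3 epimers) | CCCC[C@H](CC)C[C@H](C)CC(OC)(OO)CC | intermediate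
8 | triethyl{[(5S,7S)-7-ethyl-3-methoxy-5-methylundecan-3-yl]peroxy}silane (both C3 epimers) | CCCC[C@H](CC)C[C@H](C)CC(OC)(OO[Si](CC)(CC)CC)CC | intermediate
9 | (E)-pent-2-en-1-ol | CC/C=C/CO | starting material
10 | [(1S,2S)-2-ethylcyclopropyl]methanol | CC[C@H]1C[C@@H]1CO | intermediate
11 | (1S,2S)-2-ethylcyclopropane-1-carboxylic acid | CC[C@H]1C[C@@H]1C(=O)O | intermediate
12 | 1-[(1S,2S)-2-ethylcyclopropyl]ethan-1-one | CC[C@H]1C[C@@H]1C(C)=O | intermediate
13 | (1S,2S)-2-ethylcyclopropyl acetate | CC[C@H]1C[C@@H]1OC(C)=O | intermediate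
14 | lithium (1S,2S)-2-ethylcyclopropan-1-olate (not isolated) | CC[C@H]1C[C@@H]1[O-].[Li+] | intermediate
15 | triethyl{[(1S,2S)-2-ethylcyclopropyl]oxy}silane | CC[C@H]1C[C@@H]1O[Si](CC)(CC)CC | intermediate
16 | triethyl{[(4S,6R)-4,6-diethyl-6-[(2S,4S)-4-ethyl-2-methyloctyl]-1,2-dioxan-3-yl]oxy}silane (both C3 anomers, not isolated) | CCCC[C@H](CC)C[C@H](C)C[C@]1(CC)C[C@H](CC)C(O[Si](CC)(CC)CC)OO1 | intermediate
17 | (4S,6R)-4,6-diethyl-6-[(2S,4S)-4-ethyl-2-methyloctyl]-3-methoxy-1,2-dioxane (both C3 anomers) | CCCC[C@H](CC)C[C@H](C)C[C@]1(CC)C[C@H](CC)C(OC)OO1 | intermediate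
18 | methyl 2-[(3S,4S,6R)-4,6-diethyl-6-[(2S,4S)-4-ethyl-2-methyloctyl]-1,2-dioxan-3-yl]acetate | CCCC[C@H](CC)C[C@H](C)C[C@]1(CC)C[C@H](CC)[C@H](CC(=O)OC)OO1 | intermediate
19 | 2-[(3S,4S,6R)-4,6-diethyl-6-[(2S,4S)-4-ethyl-2-methyloctyl]-1,2-dioxan-3-yl]acetic acid | CCCC[C@H](CC)C[C@H](C)C[C@]1(CC)C[C@H](CC)[C@H](CC(=O)O)OO1 | target

Total step count: 14. Longest linear sequence: 9 steps (steps 1–6, then 12–14).

**Steps most likely to fail**

Step 12 (Proposed new method). Two processes may defeat it. The siloxycyclopropane may be too weak a σ-nucleophile, so that Criegee-type alkyl migration of the peroxycarbenium ion or acid-induced opening of 15 to the aldehyde outruns C–C bond formation. The two faces of the C6 cation may also be attacked without discrimination, which halves the usable material. The fallback uses known reactions only, sets out from 15 and 5, and returns at 17.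
- Electrophilic bromination of 15 (N-bromosuccinimide, CH2Cl2, −78 °C) opens the ring at the CH2 carbon to (R)-2-(bromomethyl)butanal F1. This is protected at once (ethane-1,2-diol, p-TsOH) as 2-[(2R)-1-bromobutan-2-yl]-1,3-dioxolane F2.
- The Grignard reagent from F2 (Mg, THF) is added to ketone 5 in the presence of CeCl3 to give the tertiary alcohol (5S,7S)-3-[(2S)-2-(1,3-dioxolan-2-yl)butyl]-7-ethyl-5-methylundecan-3-ol F3 as both carbinol epimers.
- Dehydration with methyl N-(triethylammoniumsulfonyl)carbamate gives 2-[(3S,7S,9S)-5,9-diethyl-7-methyltridec-4-en-3-yl]-1,3-dioxolane F4 together with its double-bond isomers about the same carbon.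
- Cobalt-catalysed silylperoxidation (Co(acac)2, O2, Et3SiH) converts all of these isomers into the Markovnikov peroxide {[(3S,7S,9S)-3-(1,3-dioxolan-2-yl)-5,9-diethyl-7-methyltridecan-5-yl]peroxy}triethylsilane F5.
- MeOH with p-TsOH removes the silyl group and closes the peroxyacetal to 17.
- C6 is again formed without control, so the epimers are separated at 17 as in the main route.

Step 13. Ionisation of the peroxyacetal may lead to fragmentation of the ring or to loss of the C4 configuration through the enol peroxide, and attack from the equatorial face would give the 3,4-trans isomer. The fallback avoids the cation, sets out from 17, and returns at 18.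
- Mild aqueous acid (AcOH, THF, H2O) gives the peroxy-hemiacetal (4S,6R)-4,6-diethyl-6-[(2S,4S)-4-ethyl-2-methyloctyl]-1,2-dioxan-3-ol F6.
- Horner–Wadsworth–Emmons olefination of its open hydroperoxy-aldehyde form ((MeO)2P(O)CH2CO2Me, LiCl, i-Pr2NEt, MeCN, 0 °C) gives methyl (2E,4S,6R,8S,10S)-4,6,10-triethyl-6-hydroperoxy-8-methyltetradec-2-enoate F7.
- Intramolecular oxa-Michael addition of the hydroperoxide (Et2NH, CF3CH2OH) closes the ring in a 6-exo-trig manner to 18 and its C3 epimer, which are separated.
- The open aldehyde must be kept cold and consumed quickly to protect the α-centre C4.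

Step 14. Hydroxide may deprotonate α to the ester and open the ring by retro-oxa-Michael elimination of the peroxide, scrambling C3 on reclosure, or may trigger base-induced fragmentation at the C3–H bond next to the peroxide. The fallback removes the saponification altogether, sets out from 17, and returns at 19.
- The substitution of step 13 is run with 1,1-bis(trimethylsilyloxy)ethene and Me3SiOSO2CF3 in CH2Cl2 at −78 °C. It gives trimethylsilyl 2-[(3S,4S,6R)-4,6-diethyl-6-[(2S,4S)-4-ethyl-2-methyloctyl]-1,2-dioxan-3-yl]acetate F8.
- F8 hydrolyses to 19 on work-up at pH 4.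

**Further compounds**
F1 | step 12 | (R)-2-(bromomethyl)butanal | BrC[C@H](CC)C=O
F2 | step 12 | 2-[(2R)-1-bromobutan-2-yl]-1,3-dioxolane | BrC[C@H](CC)C1OCCO1
F3 | step 12 | (5S,7S)-3-[(2S)-2-(1,3-dioxolan-2-yl)butyl]-7-ethyl-5-methylundecan-3-ol (both C3 epimers) | CCCC[C@H](CC)C[C@H](C)CC(O)(CC)C[C@H](CC)C1OCCO1
F4 | step 12 | 2-[(3S,7S,9S)-5,9-diethyl-7-methyltridec-4-en-3-yl]-1,3-dioxolane (with double-bond isomers about C5) | CCCC[C@H](CC)C[C@H](C)CC(CC)=C[C@H](CC)C1OCCO1
F5 | step 12 | {[(3S,7S,9S)-3-(1,3-dioxolan-2-yl)-5,9-diethyl-7-methyltridecan-5-yl]peroxy}triethylsilane (both C5 epimers) | CCCC[C@H](CC)C[C@H](C)CC(CC)(OO[Si](CC)(CC)CC)C[C@H](CC)C1OCCO1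
F6 | step 13 | (4S,6R)-4,6-diethyl-6-[(2S,4S)-4-ethyl-2-methyloctyl]-1,2-dioxan-3-ol | CCCC[C@H](CC)C[C@H](C)C[C@]1(CC)C[C@H](CC)C(O)OO1
F7 | step 13 | methyl (2E,4S,6R,8S,10S)-4,6,10-triethyl-6-hydroperoxy-8-methyltetradec-2-enoate | CCCC[C@H](CC)C[C@H](C)C[C@](OO)(CC)C[C@H](CC)/C=C/C(=O)OC
F8 | step 14 | trimethylsilyl 2-[(3S,4S,6R)-4,6-diethyl-6-[(2S,4S)-4-ethyl-2-methyloctyl]-1,2-dioxan-3-yl]acetate | CCCC[C@H](CC)C[C@H](C)C[C@]1(CC)C[C@H](CC)[C@H](CC(=O)O[Si](C)(C)C)OO1
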